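Everything rests on C12, the only fully substituted alkene carbon, at the end of the C9–C12 diene: its two carbon substituents (C13 and the methyl) are both disconnected, leaving a C11=C12Br2 terminus. One pot then makes two bonds by sequential Negishi couplings, the C13–C19 alkylzinc entering trans to C10 and methyl replacing the second bromine with retention, which fixes the 11E geometry; no ring is closed and the C5–C6–C7 cyclopropane, C8, C16 and the ester are only carried along. The precursor is the C1–C12 dibromodiene ester, built from the Roche ester by reagent-controlled cyclopropanation; the zinc reagent comes from (S)-citronellal, and silicon–bromine exchange at C19 ends the route.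

Key step: step 18

Remark: atoms are numbered from the ester carbon C1 along the chain through the ring, so the cyclopropane is C5–C6–C7 (C6 is the ring CH2), C8 and C16 carry methyl groups, the diene is C9=C10–C11=C12 and the bromoalkyne is C18≡C19.
Remark: CIP labels at C5, C7 and C8 change between intermediates only because substituent priorities change; no stereocentre is inverted after it is set.
Remark: the (4S,5S)-dioxaborolane in step 5 is assumed to be the mirror image of the ligand that converts (E)-cinnamyl alcohol into the (1S,2S)-cyclopropylmethanol; should the facial sense prove opposite, the (4R,5R) ligand would be used.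

Step 1
Reactants: 1 methyl (2R)-3-hydroxy-2-methylpropanoate
Product: 2 methyl (2R)-3-{[tert-butyl(dimethyl)silyl]oxy}-2-methylpropanoate
Conditions: TBSCl, imidazole, CH2Cl2, 0 °C → rt
Reagents that add atoms: tert-butyl(chloro)dimethylsilane (TBSCl), CC(C)(C)[Si](C)(C)Cl
Why: Silyl ether formation at a primary alcohol, which leaves the stereocentre that becomes C8 untouched.

Step 2
Reactants: 2 methyl (2R)-3-{[tert-butyl(dimethyl)silyl]oxy}-2-methylpropanoate
Product: 3 (2R)-3-{[tert-butyl(dimethyl)silyl]oxy}-2-methylpropanal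
Conditions: i-Bu2AlH (1.1 equiv), CH2Cl2, −78 °C; aq potassium sodium tartrate; used crude
Reagents that add atoms: none
Why: Partial hydride reduction of the ester, since the aluminium hemiacetal persists at −78 °C and releases the aldehyde only on work-up, and crude use limits epimerisation.

Step 3
Reactants: 3 (2R)-3-{[tert-butyl(dimethyl)silyl]oxy}-2-methylpropanal
Product: 4 ethyl (2E,4S)-5-{[tert-butyl(dimethyl)silyl]oxy}-4-methylpent-2-enoate
Conditions: Ph3P=CHCO2Et, CH2Cl2, 0 °C → rt
Reagents that add atoms: ethyl (triphenylphosphoranylidene)acetate, CCOC(=O)C=P(c1ccccc1)(c1ccccc1)c1ccccc1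
Why: Wittig olefination with a stabilised ylide should be E-selective and needs no base, so the α-centre of 3 should survive.

Step 4
Reactants: 4 ethyl (2E,4S)-5-{[tert-butyl(dimethyl)silyl]oxy}-4-methylpent-2-enoate
Product: 5 (2E,4S)-5-{[tert-butyl(dimethyl)silyl]oxy}-4-methylpent-2-en-1-ol
Conditions: i-Bu2AlH (2.5 equiv), CH2Cl2, −78 → 0 °C; aq potassium sodium tartrate
Reagents that add atoms: none
Why: 1,2-Hydride reduction of an enoate to the allylic alcohol, with the alkene geometry and the silyl ether unaffected.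

Step 5
Reactants: 5 (2E,4S)-5-{[tert-butyl(dimethyl)silyl]oxy}-4-methylpent-2-en-1-ol
Product: 6 [(1R,2S)-2-[(2S)-1-{[tert-butyl(dimethyl)silyl]oxy}propan-2-yl]cyclopropyl]methanol
Conditions: Et2Zn, CH2I2, DME, CH2Cl2, −10 °C; (4S,5S)-2-butyl-N,N,N′,N′-tetramethyl-1,3,2-dioxaborolane-4,5-dicarboxamide (1.2 equiv); then 5, −10 °C → rt; aq NH4Cl
Reagents that add atoms: diiodomethane, ICI
Why: Charette asymmetric Simmons–Smith cyclopropanation, in which the zinc alkoxide of 5 binds the dioxaborolane and Zn(CH2I)2 is steered to one alkene face (reagent control, expected to override the C8 centre), while concerted syn methylene transfer turns the E-alkene into the trans ring and so sets C5 and C7.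

Step 6
Reactants: 6 [(1R,2S)-2-[(2S)-1-{[tert-butyl(dimethyl)silyl]oxy}propan-2-yl]cyclopropyl]methanol
Product: 7 (1R,2S)-2-[(2S)-1-{[tert-butyl(dimethyl)silyl]oxy}propan-2-yl]cyclopropane-1-carbaldehyde
Conditions: TEMPO (10 mol %), PhI(OAc)2, CH2Cl2, rt
Reagents that add atoms: none
Why: Oxoammonium (TEMPO) oxidation of a primary alcohol stops at the aldehyde, and the cyclopropyl α-carbon resists enolisation so C5 should hold.

Step 7
Reactants: 7 (1R,2S)-2-[(2S)-1-{[tert-butyl(dimethyl)silyl]oxy}propan-2-yl]cyclopropane-1-carbaldehyde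
Product: 8 (3Z)-4-[(1S,2R)-2-[(2S)-1-{[tert-butyl(dimethyl)silyl]oxy}propan-2-yl]cyclopropyl]but-3-enoic acid
Conditions: Ph3P+CH2CH2CO2H Br− (1.5 equiv), NaN(SiMe3)2 (3.0 equiv), THF, −78 → 0 °C; then 7, −78 °C → rt; aq citric acid
Reagents that add atoms: (2-carboxyethyl)triphenylphosphonium bromide, OC(=O)CC[P+](c1ccccc1)(c1ccccc1)c1ccccc1.[Br-]
Why: Wittig olefination with the non-stabilised carboxylate ylide adds C1–C3 in one operation, and the (mainly Z) alkene geometry is irrelevant because the double bond is saturated in step 8.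

Step 8
Reactants: 8 (3Z)-4-[(1S,2R)-2-[(2S)-1-{[tert-butyl(dimethyl)silyl]oxy}propan-2-yl]cyclopropyl]but-3-enoic acid
Product: 9 4-[(1R,2R)-2-[(2S)-1-{[tert-butyl(dimethyl)silyl]oxy}propan-2-yl]cyclopropyl]butanoic acid
Conditions: TsNHNH2, NaOAc, DME/H2O, reflux
Reagents that add atoms: none
Why: Diimide reduction delivers both hydrogens in a concerted syn transfer without metal-alkyl or radical intermediates, so the vinylcyclopropane should be saturated without ring opening.

Step 9
Reactants: 9 4-[(1R,2R)-2-[(2S)-1-{[tert-butyl(dimethyl)silyl]oxy}propan-2-yl]cyclopropyl]butanoic acid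
Product: 10 methyl 4-[(1R,2R)-2-[(2S)-1-hydroxypropan-2-yl]cyclopropyl]butanoate
Conditions: HCl (0.5 M), MeOH, 0 °C → rt
Reagents that add atoms: methanol, CO
Why: Fischer esterification and acid methanolysis of the primary silyl ether run under the same conditions, to which an unactivated dialkylcyclopropane should be inert.

Step 10
Reactants: 10 methyl 4-[(1R,2R)-2-[(2S)-1-hydroxypropan-2-yl]cyclopropyl]butanoate
Product: 11 methyl 4-[(1R,2R)-2-[(2S)-1-oxopropan-2-yl]cyclopropyl]butanoate
Conditions: TEMPO (10 mol %), PhI(OAc)2, CH2Cl2, rt; used crude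
Reagents that add atoms: none
Why: Oxoammonium (TEMPO) oxidation is mild enough that the α-stereocentre C8 of the new aldehyde should not epimerise, and the ester is inert.

Step 11
Reactants: 11 methyl 4-[(1R,2R)-2-[(2S)-1-oxopropan-2-yl]cyclopropyl]butanoate
Product: 12 methyl 4-[(1R,2R)-2-[(2R,3E)-5-oxopent-3-en-2-yl]cyclopropyl]butanoate
Conditions: Ph3P=CHCHO (1.3 equiv), toluene, 70 °C
Reagents that add atoms: (triphenylphosphoranylidene)acetaldehyde, O=CC=P(c1ccccc1)(c1ccccc1)c1ccccc1
Why: Wittig olefination with the stabilised formylmethylene ylide is an E-selective two-carbon homologation under neutral conditions that spare the ester and should spare C8.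

Step 12
Reactants: 12 methyl 4-[(1R,2R)-2-[(2R,3E)-5-oxopent-3-en-2-yl]cyclopropyl]butanoate
Product: 13 methyl 4-[(1R,2R)-2-[(2R,3E)-6,6-dibromohexa-3,5-dien-2-yl]cyclopropyl]butanoate
Conditions: CBr4, PPh3, CH2Cl2, 0 °C
Reagents that add atoms: carbon tetrabromide, BrC(Br)(Br)Br
Why: Ramirez dibromo-olefination (first stage of the Corey–Fuchs sequence) through Ph3P=CBr2 is aldehyde-selective and installs C12 with both bromines.

Step 13
Reactants: 14 (3S)-3,7-dimethyloct-6-enal [(S)-citronellal]
Product: 15 (4S)-4,8-dimethylnon-7-en-1-yne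
Conditions: dimethyl (1-diazo-2-oxopropyl)phosphonate, K2CO3, MeOH, 0 °C → rt
Reagents that add atoms: dimethyl (1-diazo-2-oxopropyl)phosphonate, COP(=O)(OC)C(=[N+]=[N-])C(C)=O
Why: Ohira–Bestmann (Seyferth–Gilbert) homologation converts the aldehyde into the C18≡C19 alkyne, and the stereocentre (C16) is β to the carbonyl and so cannot epimerise.

Step 14
Reactants: 15 (4S)-4,8-dimethylnon-7-en-1-yne
Product: 17 trimethyl[(4S)-4,8-dimethylnon-7-en-1-yn-1-yl]silane, via lithium acetylide 16 (not isolated)
Conditions: n-BuLi, THF, −78 °C; Me3SiCl, −78 °C → rt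
Reagents that add atoms: chlorotrimethylsilane, C[Si](C)(C)Cl
Why: Acetylide formation and C-silylation mask the acidic alkyne C–H against the zinc and palladium chemistry and place at C19 the group that is later exchanged for bromine.

Step 15
Reactants: 17 trimethyl[(4S)-4,8-dimethylnon-7-en-1-yn-1-yl]silane
Product: 19 (4S)-4-methyl-7-(trimethylsilyl)hept-6-yn-1-ol, via aldehyde 18 (not isolated)
Conditions: O3, CH2Cl2/MeOH (4:1), −78 °C; then NaBH4 (excess), −78 → 0 °C; aq NH4Cl
Reagents that add atoms: ozone, [O-][O+]=O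
Why: Ozonolysis with reductive borohydride work-up, relying on the electron-rich trisubstituted alkene reacting far faster with ozone than the silylalkyne, and on the low temperature and prompt quench to keep the C–Si bond.

Step 16
Reactants: 19 (4S)-4-methyl-7-(trimethylsilyl)hept-6-yn-1-ol
Product: 20 [(4S)-7-iodo-4-methylhept-1-yn-1-yl]trimethylsilane
Conditions: I2, PPh3, imidazole, CH2Cl2, 0 °C → rt
Reagents that add atoms: iodine, II
Why: Appel-type (Garegg–Samuelsson) iodination through an alkoxyphosphonium ion and SN2 displacement at the primary carbon.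

Step 17
Reactants: 20 [(4S)-7-iodo-4-methylhept-1-yn-1-yl]trimethylsilane
Product: 21 [(4S)-4-methyl-7-(trimethylsilyl)hept-6-yn-1-yl]zinc iodide (titrated THF solution, used directly)
Conditions: Zn dust (activated with BrCH2CH2Br and Me3SiCl), THF, 40 °C
Reagents that add atoms: zinc, [Zn]
Why: Direct oxidative insertion of activated zinc into a primary C–I bond, which tolerates the silylalkyne.

Step 18
Reactants: 13 methyl 4-[(1R,2R)-2-[(2R,3E)-6,6-dibromohexa-3,5-dien-2-yl]cyclopropyl]butanoate; 21 [(4S)-4-methyl-7-(trimethylsilyl)hept-6-yn-1-yl]zinc iodide; 22 dimethylzinc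
Product: 24 methyl 4-[(1R,2R)-2-[(2R,3E,5E,10S)-6,10-dimethyl-13-(trimethylsilyl)trideca-3,5-dien-12-yn-2-yl]cyclopropyl]butanoate, via Z-bromodiene 23 (not isolated)
Conditions: PdCl2(DPEphos) (5 mol %), 21 (1.15 equiv), THF, 0 → 23 °C; then Pd(P(t-Bu)3)2 (5 mol %), ZnMe2 (2.5 equiv), 23 °C
Reagents that add atoms: none
Why: Zerovalent palladium formed from PdCl2(DPEphos) inserts into the C12–Br bond trans to C10, which lies beside the small C11–H and is the more accessible of the two, and transmetalation from 21 followed by reductive elimination (favoured over β-hydride elimination by the wide-bite-angle ligand) gives bromodiene 23 with C13 trans to C10. The more reactive Pd(P(t-Bu)3)2 then inserts into the remaining hindered C12–Br bond and transfers methyl from ZnMe2 fast enough that the dienylpalladium intermediate should keep its geometry, so the methyl ends up cis to C10 (11E). The closest known reaction type is the tandem Negishi coupling of 1,1-dibromoalkenes, a trans-selective monosubstitution followed by stereoretentive methylation. No ring is closed and no stereocentre is created, and C5, C7, C8 and C16 pass through unchanged. The step needs site selectivity between the geminal bromines and retention in the second coupling; the first is secured by the steric difference between the C10 side and the hydrogen side of C11, the second by the bulky electron-rich phosphine. Organozinc reagents leave the methyl ester, the silylalkyne and the allylic C8–H alone, and 21 is used in only slight excess so that little remains to compete with ZnMe2.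

Step 19
Reactants: 24 methyl 4-[(1R,2R)-2-[(2R,3E,5E,10S)-6,10-dimethyl-13-(trimethylsilyl)trideca-3,5-dien-12-yn-2-yl]cyclopropyl]butanoate
Product: 25 methyl 4-[(1R,2R)-2-[(2R,3E,5E,10S)-13-bromo-6,10-dimethyltrideca-3,5-dien-12-yn-2-yl]cyclopropyl]butanoate
Conditions: NBS (1.2 equiv), AgNO3 (0.2 equiv), acetone, rt, dark
Reagents that add atoms: N-bromosuccinimide, BrN1C(=O)CCC1=O
Why: Silver-catalysed bromodesilylation, in which the silver acetylide formed at C19 is brominated by NBS much faster than NBS should attack the diene in dry acetone in the dark.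

Compound list
1 | methyl (2R)-3-hydroxy-2-methylpropanoate | COC(=O)[C@H](C)CO | starting material
2 | methyl (2R)-3-{[tert-butyl(dimethyl)silyl]oxy}-2-methylpropanoate | COC(=O)[C@H](C)CO[Si](C)(C)C(C)(C)C | intermediate
3 | (2R)-3-{[tert-butyl(dimethyl)silyl]oxy}-2-methylpropanal | O=C[C@H](C)CO[Si](C)(C)C(C)(C)C | intermediate
4 | ethyl (2E,4S)-5-{[tert-butyl(dimethyl)silyl]oxy}-4-methylpent-2-enoate | CCOC(=O)/C=C/[C@H](C)CO[Si](C)(C)C(C)(C)C | intermediate
5 | (2E,4S)-5-{[tert-butyl(dimethyl)silyl]oxy}-4-methylpent-2-en-1-ol | OC/C=C/[C@H](C)CO[Si](C)(C)C(C)(C)C | intermediate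
6 | [(1R,2S)-2-[(2S)-1-{[tert-butyl(dimethyl)silyl]oxy}propan-2-yl]cyclopropyl]methanol | OC[C@@H]1C[C@H]1[C@H](C)CO[Si](C)(C)C(C)(C)C | intermediate
7 | (1R,2S)-2-[(2S)-1-{[tert-butyl(dimethyl)silyl]oxy}propan-2-yl]cyclopropane-1-carbaldehyde | O=C[C@@H]1C[C@H]1[C@H](C)CO[Si](C)(C)C(C)(C)C | intermediate
8 | (3Z)-4-[(1S,2R)-2-[(2S)-1-{[tert-butyl(dimethyl)silyl]oxy}propan-2-yl]cyclopropyl]but-3-enoic acid | OC(=O)C/C=C\[C@@H]1C[C@H]1[C@H](C)CO[Si](C)(C)C(C)(C)C | intermediate
9 | 4-[(1R,2R)-2-[(2S)-1-{[tert-butyl(dimethyl)silyl]oxy}propan-2-yl]cyclopropyl]butanoic acid | OC(=O)CCC[C@@H]1C[C@H]1[C@H](C)CO[Si](C)(C)C(C)(C)C | intermediate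
10 | methyl 4-[(1R,2R)-2-[(2S)-1-hydroxypropan-2-yl]cyclopropyl]butanoate | COC(=O)CCC[C@@H]1C[C@H]1[C@H](C)CO | intermediate
11 | methyl 4-[(1R,2R)-2-[(2S)-1-oxopropan-2-yl]cyclopropyl]butanoate | COC(=O)CCC[C@@H]1C[C@H]1[C@H](C)C=O | intermediate
12 | methyl 4-[(1R,2R)-2-[(2R,3E)-5-oxopent-3-en-2-yl]cyclopropyl]butanoate | COC(=O)CCC[C@@H]1C[C@H]1[C@H](C)/C=C/C=O | intermediate
13 | methyl 4-[(1R,2R)-2-[(2R,3E)-6,6-dibromohexa-3,5-dien-2-yl]cyclopropyl]butanoate | COC(=O)CCC[C@@H]1C[C@H]1[C@H](C)/C=C/C=C(Br)Br | intermediate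
14 | (3S)-3,7-dimethyloct-6-enal, (S)-citronellal | CC(C)=CCC[C@H](C)CC=O | starting material
15 | (4S)-4,8-dimethylnon-7-en-1-yne | CC(C)=CCC[C@H](C)CC#C | intermediate
16 | [(4S)-4,8-dimethylnon-7-en-1-yn-1-yl]lithium | CC(C)=CCC[C@H](C)CC#C[Li] | intermediate
17 | trimethyl[(4S)-4,8-dimethylnon-7-en-1-yn-1-yl]silane | CC(C)=CCC[C@H](C)CC#C[Si](C)(C)C | intermediate
18 | (4S)-4-methyl-7-(trimethylsilyl)hept-6-ynal | O=CCC[C@H](C)CC#C[Si](C)(C)C | intermediate
19 | (4S)-4-methyl-7-(trimethylsilyl)hept-6-yn-1-ol | OCCC[C@H](C)CC#C[Si](C)(C)C | intermediate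
20 | [(4S)-7-iodo-4-methylhept-1-yn-1-yl]trimethylsilane | ICCC[C@H](C)CC#C[Si](C)(C)C | intermediate
21 | [(4S)-4-methyl-7-(trimethylsilyl)hept-6-yn-1-yl]zinc iodide | I[Zn]CCC[C@H](C)CC#C[Si](C)(C)C | intermediate
22 | dimethylzinc | C[Zn]C | starting material
23 | methyl 4-[(1R,2R)-2-[(2R,3E,5Z,10S)-6-bromo-10-methyl-13-(trimethylsilyl)trideca-3,5-dien-12-yn-2-yl]cyclopropyl]butanoate | COC(=O)CCC[C@@H]1C[C@H]1[C@H](C)/C=C/C=C(\Br)CCC[C@H](C)CC#C[Si](C)(C)C | intermediate
24 | methyl 4-[(1R,2R)-2-[(2R,3E,5E,10S)-6,10-dimethyl-13-(trimethylsilyl)trideca-3,5-dien-12-yn-2-yl]cyclopropyl]butanoate | COC(=O)CCC[C@@H]1C[C@H]1[C@H](C)/C=C/C=C(\C)CCC[C@H](C)CC#C[Si](C)(C)C | intermediate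
25 | methyl 4-[(1R,2R)-2-[(2R,3E,5E,10S)-13-bromo-6,10-dimethyltrideca-3,5-dien-12-yn-2-yl]cyclopropyl]butanoate | COC(=O)CCC[C@@H]1C[C@H]1[C@H](C)/C=C/C=C(\C)CCC[C@H](C)CC#CBr | target

Total step count: 19. Longest linear sequence: 14 steps (steps 1–12, then 18 and 19); the zinc reagent branch (steps 13–17) is 5 steps.

Steps most likely to fail

Step 18. The first oxidative addition may lose its site selectivity, the dienylpalladium intermediate may isomerise before methyl transfer (scrambling the C11=C12 geometry), or leftover 21 may transfer a second alkyl group. The fallback sets out from 11 and 20 and comes back at 24; it fixes the C11=C12 geometry by syn-carbometalation and closes the diene at C10–C11 instead. Iodide 20 would be alkylated with HC≡CLi (THF/DMPU, −78 °C → rt) to give trimethyl[(4S)-4-methylnona-1,8-diyn-1-yl]silane F1. Zirconium-catalysed methylalumination of its terminal alkyne (Me3Al, Cp2ZrCl2, CH2Cl2, 0 °C → rt) should give dimethyl[(1E,6S)-2,6-dimethyl-9-(trimethylsilyl)non-1-en-8-yn-1-yl]alumane F2, which is not isolated. Aldehyde 11 would be converted by Takai iodo-olefination (CrCl2, CHI3, THF, 0 °C) into methyl 4-[(1R,2R)-2-[(2S,3E)-4-iodobut-3-en-2-yl]cyclopropyl]butanoate F3. Palladium-catalysed alkenyl–alkenyl coupling of F2 with F3 (Pd(PPh3)4, ZnCl2, THF, rt) should then give 24 with both alkene geometries retained.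

Step 11. Olefination of the α-branched aldehyde may be sluggish, C8 may epimerise on prolonged heating, and the enal product may be homologated a second time. The fallback sets out from 11 and comes back at 12. Methylenation at low temperature (Ph3PCH3Br, KN(SiMe3)2, THF, −78 → 0 °C) would give methyl 4-[(1R,2R)-2-[(2R)-but-3-en-2-yl]cyclopropyl]butanoate F4. Cross-metathesis of F4 with excess crotonaldehyde (second-generation Hoveyda–Grubbs catalyst, CH2Cl2, 40 °C) should deliver the E-enal 12 under neutral conditions.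

Step 19. Electrophilic bromine may add to the electron-rich C9–C12 diene, or allylic bromination may occur, in competition with exchange at C19. The fallback sets out from 24 and comes back at 25. Protodesilylation (K2CO3, MeOH, 0 °C) would give methyl 4-[(1R,2R)-2-[(2R,3E,5E,10S)-6,10-dimethyltrideca-3,5-dien-12-yn-2-yl]cyclopropyl]butanoate F5. The terminal alkyne would then be brominated through its amidine-generated acetylide without silver (NBS, DBU, MeCN, 0 °C, a few minutes), which should be complete before the diene is engaged.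

Further compounds
F1 | step 18 | trimethyl[(4S)-4-methylnona-1,8-diyn-1-yl]silane | C#CCCC[C@H](C)CC#C[Si](C)(C)C
F2 | step 18 | dimethyl[(1E,6S)-2,6-dimethyl-9-(trimethylsilyl)non-1-en-8-yn-1-yl]alumane | C[Al](C)/C=C(\C)CCC[C@H](C)CC#C[Si](C)(C)C
F3 | step 18 | methyl 4-[(1R,2R)-2-[(2S,3E)-4-iodobut-3-en-2-yl]cyclopropyl]butanoate | COC(=O)CCC[C@@H]1C[C@H]1[C@H](C)/C=C/I
F4 | step 11 | methyl 4-[(1R,2R)-2-[(2R)-but-3-en-2-yl]cyclopropyl]butanoate | COC(=O)CCC[C@@H]1C[C@H]1[C@H](C)C=C
F5 | step 19 | methyl 4-[(1R,2R)-2-[(2R,3E,5E,10S)-6,10-dimethyltrideca-3,5-dien-12-yn-2-yl]cyclopropyl]butanoate | COC(=O)CCC[C@@H]1C[C@H]1[C@H](C)/C=C/C=C(\C)CCC[C@H](C)CC#C
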